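**Retrosynthetic overview**

1. The key disconnection is C(CH3)2–CH(OH). Thiazole N3=C2 sits directly on the quaternary carbon, so N3=C2–C(CH3)2–CH(OH) is an aza-aldol (β-hydroxy-imine) array. With a C2-isopropenyl group in its place, N3=C2–C(CH3)=CH2 is a 1-azadiene, and conjugate hydride addition unmasks the fully substituted aza-enolate at exactly that carbon.
2. The key step is an enantioselective copper-hydride reductive aza-aldol coupling of the complete 2-isopropenylthiazole half with the complete (Z)-dienyl carbamate aldehyde. It forms the C–C bond, the gem-dimethyl quaternary carbon and the only stereocentre, and it ends the synthesis.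
3. Thiazole half: ethyl 2-(2-bromothiazol-4-yl)acetate, DIBAL-H to the aldehyde, Z-selective Wittig (skipped diene), Suzuki–Miyaura coupling (isopropenyl).
4. Aldehyde half: but-3-yn-1-amine, methyl carbamate, Markovnikov hydroiodination, Sonogashira coupling with but-3-yn-1-ol, Boland reduction (Z-diene), Dess–Martin oxidation.
5. Rings: the thiazole is the only ring and is bought intact; no ring is formed or opened in the route.

Key step: step 9

Assumption: no model predicts which ligand enantiomer in step 9 sends the aza-enolate to the Si face of the aldehyde (the face that gives the 7R carbinol); (S,S)-Ph-BPE is written, and its equally available mirror image takes its place if the sense is the opposite.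

**Route**

Step 1
Reactants: 1 ethyl 2-(2-bromo-1,3-thiazol-4-yl)acetate
Product: 2 2-(2-bromo-1,3-thiazol-4-yl)acetaldehyde
Conditions: DIBAL-H (1.05 equiv), CH2Cl2, −78 °C; MeOH, then aq. Rochelle salt
Reagents that add atoms: none
Why: DIBAL-H partial reduction of an ester should stop at the aldehyde because the aluminium hemiacetal is stable at −78 °C and collapses only on work-up, and the C2–Br bond is inert to the hydride.

Step 2
Reactants: 2 2-(2-bromo-1,3-thiazol-4-yl)acetaldehyde; 3 (but-3-en-1-yl)triphenylphosphonium bromide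
Product: 5 2-bromo-4-[(2Z)-hexa-2,5-dien-1-yl]-1,3-thiazole, via phosphorus ylide 4 (not isolated)
Conditions: 3 (1.15 equiv), NaHMDS (1.1 equiv), THF, −78 → 0 °C; then 2, −78 °C → rt
Reagents that add atoms: none
Why: Wittig olefination with a lithium-free non-stabilised ylide is under kinetic control and should give the 2Z-alkene of the skipped diene, and the ylide is made with a slight deficit of base so that no amide is left to enolise 2 or to metalate C5–H.

Step 3
Reactants: 5 2-bromo-4-[(2Z)-hexa-2,5-dien-1-yl]-1,3-thiazole; 6 4,4,5,5-tetramethyl-2-(prop-1-en-2-yl)-1,3,2-dioxaborolane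
Product: 7 4-[(2Z)-hexa-2,5-dien-1-yl]-2-(prop-1-en-2-yl)-1,3-thiazole
Conditions: Pd(dppf)Cl2 (3 mol%), K3PO4, 1,4-dioxane/H2O (10:1), 60 °C
Reagents that add atoms: none
Why: Suzuki–Miyaura coupling at the activated C2–Br bond (flanked by N and S) should install the isopropenyl group late, so that the azadiene never meets DIBAL-H or the ylide, and the phosphate base leaves the skipped diene unmoved.

Step 4
Reactants: 8 but-3-yn-1-amine hydrochloride
Product: 9 methyl N-(but-3-yn-1-yl)carbamate
Conditions: ClCO2Me, Et3N (2.2 equiv), CH2Cl2, 0 °C → rt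
Reagents that add atoms: methyl chloroformate, COC(=O)Cl
Why: N-acylation of the primary amine by the chloroformate (carbamate formation) should be clean, triethylamine freeing the amine from its salt and taking up the second HCl.

Step 5
Reactants: 9 methyl N-(but-3-yn-1-yl)carbamate
Product: 10 methyl N-(3-iodobut-3-en-1-yl)carbamate
Conditions: NaI, Me3SiCl, H2O (0.5 equiv), MeCN, 0 °C → rt, dark
Reagents that add atoms: sodium iodide, [Na+].[I-]
Why: Markovnikov hydroiodination of the terminal alkyne by HI made in situ (proton to the terminal carbon, iodide to the internal one) should give the 2-iodo-1-alkene, and in wet acetonitrile at room temperature the methyl carbamate is not dealkylated.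

Step 6
Reactants: 10 methyl N-(3-iodobut-3-en-1-yl)carbamate; 11 but-3-yn-1-ol
Product: 12 methyl N-(7-hydroxy-3-methylidenehept-4-yn-1-yl)carbamate
Conditions: Pd(PPh3)2Cl2 (2 mol%), CuI (4 mol%), Et3N, THF, rt
Reagents that add atoms: none
Why: Sonogashira coupling of a vinyl iodide with a terminal alkyne runs at room temperature and tolerates the free hydroxyl and the N–H carbamate.

Step 7
Reactants: 12 methyl N-(7-hydroxy-3-methylidenehept-4-yn-1-yl)carbamate
Product: 13 methyl N-[(4Z)-7-hydroxy-3-methylidenehept-4-en-1-yl]carbamate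
Conditions: Zn(Cu/Ag), MeOH/H2O (1:1), 45 °C
Reagents that add atoms: none
Why: Boland reduction: activated zinc reduces only the conjugated triple bond by cis delivery of two hydrogens from the protic medium, which should set the 4Z geometry without over-reduction.

Step 8
Reactants: 13 methyl N-[(4Z)-7-hydroxy-3-methylidenehept-4-en-1-yl]carbamate
Product: 14 methyl N-[(4Z)-3-methylidene-7-oxohept-4-en-1-yl]carbamate
Conditions: Dess–Martin periodinane, NaHCO3, CH2Cl2, 0 °C; cold filtration through Florisil; used at once
Reagents that add atoms: none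
Why: Dess–Martin oxidation under bicarbonate buffer is fast, near neutral and non-enolising, as the β,γ-unsaturated aldehyde requires, and 14 is neither chromatographed nor stored.

Step 9
Reactants: 7 4-[(2Z)-hexa-2,5-dien-1-yl]-2-(prop-1-en-2-yl)-1,3-thiazole; 14 methyl N-[(4Z)-3-methylidene-7-oxohept-4-en-1-yl]carbamate
Product: 18 mycothiazole (methyl N-[(4Z,7R)-8-{4-[(2Z)-hexa-2,5-dien-1-yl]-1,3-thiazol-2-yl}-7-hydroxy-8-methyl-3-methylidenenon-4-en-1-yl]carbamate), via copper aza-enolate 15 (not isolated), via copper alkoxide 16 (not isolated), via silyl ether 17 (not isolated)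
Conditions: Cu(OAc)2 (5 mol%), (S,S)-Ph-BPE (6 mol%), (MeO)2MeSiH (3 equiv), THF, 0 °C, 14 added over 6 h to 7 (1.3 equiv); then NH4F (cat.), MeOH, rt
Reagents that add atoms: none
Why: Proposed new method: ligated Cu–H adds in the 1,4 sense to the 1-azadiene N3=C2–C(CH3)=CH2 of 7 (hydride to the terminal CH2, copper to N3) to give aza-enolate 15, whose exocyclic carbon attacks the aldehyde of 14 through a six-membered chair-like Cu–N3–C2=C···C=O transition state, so that the C–C bond, the gem-dimethyl quaternary carbon and the re-aromatised thiazole form together; alkoxide 16 is turned over by Si–H σ-bond metathesis to silyl ether 17 and Cu–H, and methanolysis frees 18. The closest known reaction type is the copper hydride/bisphosphine-catalysed enantioselective reductive coupling of 2-alkenylazaarenes with ketones, supported by copper hydride reductive couplings that engage aldehydes; untested are the α-branched alkenyl group and this aldehyde class. No ring is closed. The single new stereocentre (7R) is controlled by the chiral bisphosphine on copper, which must expose the Si face of the aldehyde in the cyclic transition state; the nucleophilic carbon carries two methyl groups, so no enolate-geometry or second-stereocentre problem arises. The step needs chemoselective hydrocupration of the azadiene ahead of 1,2-reduction of the aldehyde and of hydrocupration of the 1,3-diene and the isolated alkenes: conjugation with N3, which also directs copper, makes the isopropenyl group the only polarised alkene, and slow addition of 14 to an excess of 7 keeps the copper as 15, so that the aldehyde meets the aza-enolate and not Cu–H. It also needs the nucleophile at the branched carbon only, which the conjugate hydride addition fixes and which deprotonation of a 2-isopropylthiazole could not (C5–H and the allylic C4–CH2 compete).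

**Compound list**

1 | ethyl 2-(2-bromo-1,3-thiazol-4-yl)acetate | CCOC(=O)Cc1csc(Br)n1 | starting material
2 | 2-(2-bromo-1,3-thiazol-4-yl)acetaldehyde | O=CCc1csc(Br)n1 | intermediate
3 | (but-3-en-1-yl)triphenylphosphonium bromide | C=CCC[P+](c1ccccc1)(c1ccccc1)c1ccccc1.[Br-] | starting material
4 | (but-3-en-1-ylidene)triphenyl-λ5-phosphane (ylide of 3) | C=CCC=P(c1ccccc1)(c1ccccc1)c1ccccc1 | intermediate
5 | 2-bromo-4-[(2Z)-hexa-2,5-dien-1-yl]-1,3-thiazole | C=CC/C=C\Cc1csc(Br)n1 | intermediate
6 | 4,4,5,5-tetramethyl-2-(prop-1-en-2-yl)-1,3,2-dioxaborolane | C=C(C)B1OC(C)(C)C(C)(C)O1 | starting material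
7 | 4-[(2Z)-hexa-2,5-dien-1-yl]-2-(prop-1-en-2-yl)-1,3-thiazole | C=CC/C=C\Cc1csc(C(C)=C)n1 | intermediate
8 | but-3-yn-1-amine hydrochloride | C#CCCN.Cl | starting material
9 | methyl N-(but-3-yn-1-yl)carbamate | C#CCCNC(=O)OC | intermediate
10 | methyl N-(3-iodobut-3-en-1-yl)carbamate | C=C(I)CCNC(=O)OC | intermediate
11 | but-3-yn-1-ol | C#CCCO | starting material
12 | methyl N-(7-hydroxy-3-methylidenehept-4-yn-1-yl)carbamate | OCCC#CC(=C)CCNC(=O)OC | intermediate
13 | methyl N-[(4Z)-7-hydroxy-3-methylidenehept-4-en-1-yl]carbamate | OCC/C=C\C(=C)CCNC(=O)OC | intermediate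
14 | methyl N-[(4Z)-3-methylidene-7-oxohept-4-en-1-yl]carbamate | O=CC/C=C\C(=C)CCNC(=O)OC | intermediate
15 | copper(I) aza-enolate, 3-cuprio-4-[(2Z)-hexa-2,5-dien-1-yl]-2-(propan-2-ylidene)-2,3-dihydro-1,3-thiazole (bisphosphine on copper not drawn) | C=CC/C=C\CC1=CSC(=C(C)C)N1[Cu] | intermediate
16 | copper(I) (7R)-alkoxide of 18 (bisphosphine on copper not drawn) | C=CC/C=C\Cc1csc(C(C)(C)[C@H](O[Cu])C/C=C\C(=C)CCNC(=O)OC)n1 | intermediate
17 | (7R)-dimethoxy(methyl)silyl ether of 18 | C=CC/C=C\Cc1csc(C(C)(C)[C@H](O[Si](C)(OC)OC)C/C=C\C(=C)CCNC(=O)OC)n1 | intermediate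
18 | mycothiazole, methyl N-[(4Z,7R)-8-{4-[(2Z)-hexa-2,5-dien-1-yl]-1,3-thiazol-2-yl}-7-hydroxy-8-methyl-3-methylidenenon-4-en-1-yl]carbamate | C=CC/C=C\Cc1csc(C(C)(C)[C@H](O)C/C=C\C(=C)CCNC(=O)OC)n1 | target

**Step count**

Total: 9 steps. Longest linear sequence: 6 steps (steps 4, 5, 6, 7, 8, 9).

**Steps most likely to fail**

Step 9 (Proposed new method). Three processes may defeat it:
- Copper hydride may reduce the aldehyde to the alcohol before it meets the aza-enolate.
- Basic copper species may move the C4=C5 double bond of the aldehyde into conjugation, or the carbamate N–H may protonate the aza-enolate.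
- The ligand may differentiate the two aldehyde faces poorly.

The fallback uses known chemistry, sets out from 7 and 14 and comes back at 18. Copper hydride conjugate reduction of 7 (Cu(OAc)2/bisphosphine cat., silane, t-BuOH, toluene) should give 4-[(2Z)-hexa-2,5-dien-1-yl]-2-(propan-2-yl)-1,3-thiazole F1. Soft enolisation with 9-BBN triflate and iPr2NEt in CH2Cl2, where N-borylation acidifies only the C2-alkyl C–H, should give the boron aza-enolate 3-(9-borabicyclo[3.3.1]nonan-9-yl)-4-[(2Z)-hexa-2,5-dien-1-yl]-2-(propan-2-ylidene)-2,3-dihydro-1,3-thiazole F2, which is not isolated. Addition of 14 at −78 °C and buffered oxidative work-up should give the racemic alcohol F3, with no hydride and no basic metal species present. Dess–Martin oxidation should give the ketone F4. Corey–Bakshi–Shibata reduction with (S)-Me-CBS and catecholborane at −78 °C, the tertiary alkyl side acting as the large group, should then give 18.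

Step 8. The C4=C5 double bond of the β,γ-unsaturated aldehyde may migrate into conjugation (2,4-dienal) during oxidation or before use. The fallback assembles the diene after the fragment union; it sets out from 7 and 10 and comes back at 18. Commercial 4-(trimethylsilyl)but-3-yn-1-ol is oxidised (Dess–Martin) to 4-(trimethylsilyl)but-3-ynal F5, which has no diene to drive migration. Coupling with 7 under the conditions of step 9 should give (3R)-2-{4-[(2Z)-hexa-2,5-dien-1-yl]-1,3-thiazol-2-yl}-2-methyl-6-(trimethylsilyl)hex-5-yn-3-ol F6. K2CO3 in MeOH should remove the C-silyl group to give the terminal alkyne F7. Sonogashira coupling with 10 should give the enyne F8, and Boland reduction as in step 7 should give 18.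

Step 2. The strongly basic non-stabilised ylide may enolise the heteroarylacetaldehyde (self-condensation), and the Z/E ratio may erode. The fallback makes the alkene by cross-coupling; it sets out from 2 and comes back at 5. Stork–Zhao olefination of 2 with the less basic iodomethylene ylide (Ph3P+CH2I I−, NaHMDS, THF/DMPU, −78 °C) should give 2-bromo-4-[(2Z)-3-iodoprop-2-en-1-yl]-1,3-thiazole F9. Stille coupling with allyltributylstannane (Pd2(dba)3, AsPh3, DMF, rt), in which the vinyl iodide reacts ahead of the C2–Br bond, should give 5 with the Z geometry retained.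

Further compounds
F1 | step 9 | 4-[(2Z)-hexa-2,5-dien-1-yl]-2-(propan-2-yl)-1,3-thiazole | C=CC/C=C\Cc1csc(C(C)C)n1
F2 | step 9 | 3-(9-borabicyclo[3.3.1]nonan-9-yl)-4-[(2Z)-hexa-2,5-dien-1-yl]-2-(propan-2-ylidene)-2,3-dihydro-1,3-thiazole | C=CC/C=C\CC1=CSC(=C(C)C)N1B2C3CCCC2CCC3
F3 | step 9 | racemic methyl N-[(4Z)-8-{4-[(2Z)-hexa-2,5-dien-1-yl]-1,3-thiazol-2-yl}-7-hydroxy-8-methyl-3-methylidenenon-4-en-1-yl]carbamate | C=CC/C=C\Cc1csc(C(C)(C)C(O)C/C=C\C(=C)CCNC(=O)OC)n1
F4 | step 9 | methyl N-[(4Z)-8-{4-[(2Z)-hexa-2,5-dien-1-yl]-1,3-thiazol-2-yl}-8-methyl-3-methylidene-7-oxonon-4-en-1-yl]carbamate | C=CC/C=C\Cc1csc(C(C)(C)C(=O)C/C=C\C(=C)CCNC(=O)OC)n1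
F5 | step 8 | 4-(trimethylsilyl)but-3-ynal | C[Si](C)(C)C#CCC=O
F6 | step 8 | (3R)-2-{4-[(2Z)-hexa-2,5-dien-1-yl]-1,3-thiazol-2-yl}-2-methyl-6-(trimethylsilyl)hex-5-yn-3-ol | C=CC/C=C\Cc1csc(C(C)(C)[C@H](O)CC#C[Si](C)(C)C)n1
F7 | step 8 | (3R)-2-{4-[(2Z)-hexa-2,5-dien-1-yl]-1,3-thiazol-2-yl}-2-methylhex-5-yn-3-ol | C=CC/C=C\Cc1csc(C(C)(C)[C@H](O)CC#C)n1
F8 | step 8 | methyl N-[(7R)-8-{4-[(2Z)-hexa-2,5-dien-1-yl]-1,3-thiazol-2-yl}-7-hydroxy-8-methyl-3-methylidenenon-4-yn-1-yl]carbamate | C=CC/C=C\Cc1csc(C(C)(C)[C@H](O)CC#CC(=C)CCNC(=O)OC)n1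
F9 | step 2 | 2-bromo-4-[(2Z)-3-iodoprop-2-en-1-yl]-1,3-thiazole | I/C=C\Cc1csc(Br)n1
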